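## Retrosynthetic overview

- Target ⇐ fluoride desilylation with in-situ O-methylation of a 2',3'-O-(di-tert-butylsilylene) catechol, then methylation of the 5-OH (last step, three O–Me bonds).
- Silylene catechol ⇐ anodic Pd-catalysed, silanol-directed C2'–H oxygenation of the 3'-O–Si(tBu)2OH ether. This forms the key C2'–O bond; C4' carries OMe, so C2' is the only ortho C–H.
- Silanol ⇐ 7-O-methylhesperetin ⇐ (2S)-hesperetin ⇐ hesperidin (glycoside methanolysis, acidity-controlled 7-O-methylation, 3'-O-silylation).
- The (S) centre at C2 is bought with hesperidin and no bond to it is made or broken. The A, B and pyranone rings are all bought; the only ring formed is the temporary benzodioxasilole (step 4), opened again in step 5.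

Assumption: hesperidin is used as the natural (2S)-epimer, with epimeric purity checked by chiral HPLC; bulk hesperetin aglycone is avoided because it is often partly racemic.

## Route

Step 1
Reactants: 1 hesperidin [(2S)-hesperetin 7-O-(6-O-α-L-rhamnopyranosyl-β-D-glucopyranoside)]
Product: 2 (2S)-hesperetin [(2S)-5,7-dihydroxy-2-(3-hydroxy-4-methoxyphenyl)chroman-4-one]
Conditions: conc. H2SO4 (ca. 1.5 M), MeOH, reflux, 8 h
Reagents that add atoms: none
Why: Acid-catalysed glycoside methanolysis cleaves the aryl glycosidic acetal at the anomeric carbon and leaves O7 on the aglycone; C2 is untouched because no base is present to trigger retro-oxa-Michael ring opening.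

Step 2
Reactants: 2 (2S)-hesperetin
Product: 3 (2S)-5-hydroxy-2-(3-hydroxy-4-methoxyphenyl)-7-methoxychroman-4-one (7-O-methylhesperetin)
Conditions: MeI (1.1 equiv), KHCO3 (1.5 equiv), DMF, 40 °C
Reagents that add atoms: methyl iodide, CI
Why: Williamson etherification under acidity control, since bicarbonate ionises only the 7-OH (para to C=O, pKa about 7.5) and not the 3'-OH (about 10) or the H-bonded 5-OH; C2 is untouched.

Step 3
Reactants: 3 (2S)-5-hydroxy-2-(3-hydroxy-4-methoxyphenyl)-7-methoxychroman-4-one
Product: 5 (2S)-2-{3-[(di-tert-butyl)(hydroxy)silyl]oxy-4-methoxyphenyl}-5-hydroxy-7-methoxychroman-4-one, via aryloxysilyl triflate 4 (not isolated)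
Conditions: tBu2Si(OTf)2 (1.1 equiv), 2,6-lutidine, CH2Cl2, −78 → 0 °C; then aq. NaHCO3, rt
Reagents that add atoms: di-tert-butylsilyl bis(trifluoromethanesulfonate), CC(C)(C)[Si](OS(=O)(=O)C(F)(F)F)(OS(=O)(=O)C(F)(F)F)C(C)(C)C; water, O
Why: O-silylation of the free 3'-OH with a silyl bis-triflate (the 5-OH is tied up in a strong H-bond to C4=O and reacts much more slowly at low temperature), then hydrolysis of the remaining hindered Si–OTf to the stable di-tert-butylsilanol; C2 is untouched.

Step 4
Reactants: 5 (2S)-2-{3-[(di-tert-butyl)(hydroxy)silyl]oxy-4-methoxyphenyl}-5-hydroxy-7-methoxychroman-4-one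
Product: 6 (2S)-2-(2,2-di-tert-butyl-7-methoxy-1,3,2-benzodioxasilol-4-yl)-5-hydroxy-7-methoxychroman-4-one
Conditions: Pd(OPiv)2 (10 mol %), KOPiv (1 equiv), PivOH (5 equiv), nBu4NBF4 (0.1 M), MeCN, 60 °C; divided cell (Nafion), graphite-felt anode | Pt cathode, +1.1 V vs Ag/AgCl, ca. 2.3 F/mol
Reagents that add atoms: none
Why: Proposed new method: anodic silanol-directed Pd-catalysed dehydrogenative C–H oxygenation – pivalate-assisted (CMD) cyclopalladation directed by the Si–OH can only occur at C2' because the other ortho carbon C4' carries OMe, the six-membered C,O-palladacycle is oxidised at the anode (Pd(II) to Pd(III)/Pd(IV)) at a potential expected to lie below the onset of the methoxyarene rings (to be checked by CV), and C(sp2)–O reductive elimination onto the silanolate oxygen (or onto pivalate followed by O-to-Si transfer, same product) closes the dioxasilole and returns Pd(II) while protons are reduced to H2 in the separate cathode chamber; the closest known reactions are the silanol-directed Pd(II)/Pd(IV) oxygenation of phenols to catechols with PhI(OAc)2 and anodic Pd-catalysed directed C–H acetoxylation of oxime ethers, and C2 is not involved in this acidic, base-free medium.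

Step 5
Reactants: 6 (2S)-2-(2,2-di-tert-butyl-7-methoxy-1,3,2-benzodioxasilol-4-yl)-5-hydroxy-7-methoxychroman-4-one
Product: 8 (2S)-5,7-dimethoxy-2-(2,3,4-trimethoxyphenyl)chroman-4-one, via 5-hydroxy tetramethyl ether 7 (not isolated)
Conditions: CsF (3 equiv), MeI (10 equiv), DMF, 0 °C → rt; then Cs2CO3 (1.2 equiv), rt
Reagents that add atoms: methyl iodide, CI
Why: Fluoride-induced Si–O cleavage of the strained dioxasilole with in-situ Williamson O-methylation of each phenoxide as it is released (excess MeI keeps the 2'-phenoxide short-lived), then carbonate-mediated Williamson methylation of the H-bonded 5-OH; no bond to C2 is broken, and any ring-opened phenoxide would be trapped as a separable chalcone methyl ether and not return as racemic flavanone.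

## Compound list

1 | hesperidin, (2S)-hesperetin 7-O-(6-O-α-L-rhamnopyranosyl-β-D-glucopyranoside) | C[C@H]1[C@@H]([C@H]([C@H]([C@@H](O1)OC[C@@H]2[C@H]([C@@H]([C@H]([C@@H](O2)OC3=CC(=C4C(=O)C[C@H](OC4=C3)C5=CC(=C(C=C5)OC)O)O)O)O)O)O)O)O | starting material
2 | (2S)-5,7-dihydroxy-2-(3-hydroxy-4-methoxyphenyl)chroman-4-one, (2S)-hesperetin | O=C1C[C@H](Oc2cc(O)cc(O)c21)c1ccc(OC)c(O)c1 | intermediate
3 | (2S)-5-hydroxy-2-(3-hydroxy-4-methoxyphenyl)-7-methoxychroman-4-one | O=C1C[C@H](Oc2cc(OC)cc(O)c21)c1ccc(OC)c(O)c1 | intermediate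
4 | di-tert-butyl{5-[(2S)-5-hydroxy-7-methoxy-4-oxochroman-2-yl]-2-methoxyphenoxy}silyl trifluoromethanesulfonate | O=C1C[C@H](Oc2cc(OC)cc(O)c21)c1ccc(OC)c(O[Si](OS(=O)(=O)C(F)(F)F)(C(C)(C)C)C(C)(C)C)c1 | intermediate
5 | (2S)-2-{3-[(di-tert-butyl)(hydroxy)silyl]oxy-4-methoxyphenyl}-5-hydroxy-7-methoxychroman-4-one | O=C1C[C@H](Oc2cc(OC)cc(O)c21)c1ccc(OC)c(O[Si](O)(C(C)(C)C)C(C)(C)C)c1 | intermediate
6 | (2S)-2-(2,2-di-tert-butyl-7-methoxy-1,3,2-benzodioxasilol-4-yl)-5-hydroxy-7-methoxychroman-4-one | O=C1C[C@H](Oc2cc(OC)cc(O)c21)c1ccc(OC)c2O[Si](C(C)(C)C)(C(C)(C)C)Oc12 | intermediate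
7 | (2S)-5-hydroxy-7-methoxy-2-(2,3,4-trimethoxyphenyl)chroman-4-one | O=C1C[C@H](Oc2cc(OC)cc(O)c21)c1ccc(OC)c(OC)c1OC | intermediate
8 | (2S)-5,7-dimethoxy-2-(2,3,4-trimethoxyphenyl)chroman-4-one | COc1cc(OC)c2c(c1)O[C@H](c1ccc(OC)c(OC)c1OC)CC2=O | target

## Step count and risks

Total step count: 5. Longest linear sequence: 5.

The three steps most likely to fail:

**Step 4 (proposed new step).** The risks are Pd(II)-mediated dehydrogenation of the flavanone to the flavone, direct anodic oxidation of the electron-rich rings, slow palladation at the hindered C2', and Pd binding to the 5-OH/C4=O chelate. The fallback is known chemistry and replaces the anode by a two-electron acetoxy-transfer oxidant. It sets out from 5: Pd(OPiv)2 (5 mol %) and PhI(OAc)2 (2 equiv) in toluene at 80–100 °C give, by silanol-directed Pd(II)/Pd(IV) C–H acetoxylation, the ortho-acetoxy aryloxysilanol F1. F1 closes in the flask by acyl transfer and silyl ether formation with loss of acetic acid, and the route comes back at 6.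

**Step 5.** The risks are base-induced opening of the pyranone (chalcone formation, or an o-quinone methide from the transient 2'-phenoxide) with loss of yield or ee, incomplete second Si–O cleavage, and sluggish methylation of the chelated 5-OH. The fallback separates the events and avoids base until the end. It sets out from 6: HF·pyridine in THF at 0 °C gives the catechol (2S)-2-(2,3-dihydroxy-4-methoxyphenyl)-5-hydroxy-7-methoxychroman-4-one F2. TMSCHN2 in MeOH/toluene at rt then methylates the two B-ring phenols without base, giving 7, this time isolated. The chelated 5-OH is finally methylated with MeI/Ag2O in CH2Cl2 at rt, and the route comes back at 8.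

**Step 3.** The risks are over-silylation at the 5-OH (which would later direct oxygenation to C6), silyl enol ether formation at C4, and bis-aryloxysilane dimer. The fallback uses a much less electrophilic silicon reagent and makes the Si–OH by oxidation. It sets out from 3: tBu2SiHCl and imidazole in DMF at rt give the hydrosilyl ether (2S)-2-{3-[(di-tert-butylsilyl)oxy]-4-methoxyphenyl}-5-hydroxy-7-methoxychroman-4-one F3. Its Si–H is then converted to Si–OH with water under [RuCl2(p-cymene)]2 catalysis in MeCN (catalytic hydrolytic oxidation of a hydrosilane), and the route comes back at 5.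

## Further compounds

F1 | step 4 | (2S)-2-{2-acetoxy-3-[(di-tert-butyl)(hydroxy)silyl]oxy-4-methoxyphenyl}-5-hydroxy-7-methoxychroman-4-one | O=C1C[C@H](Oc2cc(OC)cc(O)c21)c1ccc(OC)c(O[Si](O)(C(C)(C)C)C(C)(C)C)c1OC(C)=O
F2 | step 5 | (2S)-2-(2,3-dihydroxy-4-methoxyphenyl)-5-hydroxy-7-methoxychroman-4-one | O=C1C[C@H](Oc2cc(OC)cc(O)c21)c1ccc(OC)c(O)c1O
F3 | step 3 | (2S)-2-{3-[(di-tert-butylsilyl)oxy]-4-methoxyphenyl}-5-hydroxy-7-methoxychroman-4-one | O=C1C[C@H](Oc2cc(OC)cc(O)c21)c1ccc(OC)c(O[SiH](C(C)(C)C)C(C)(C)C)c1
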